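**Plan** (eremophilane numbering: ring A = C1–C5 and C10; ring B = C5–C10; C14 on C5, C15 on C4, isopropenyl on C7)
1. Retrosynthetic cuts, in order: C9–O (tiglate); C7–C11 together with C8=O ⇐ C8–NO2 on a ring B C7=C8 nitroalkene; C8–C9 (ring B); nitroalkene ⇐ allyl; C3–O (senecioate); C5–C6 (allyl) and C5–C14 (methyl); C4=C5 (aldol) and C1–C10 (Michael).
2. Forward: ring A is built first from aldehyde 1 and enone 2 and then receives the C5 quaternary centre, the C3 ester, the nitroalkene arm and the C9 aldehyde. Ring B is closed through C8–C9, and isopropenyl, ketone and tiglate follow.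
3. Enabling feature: in ring B the ketone carbon C8 lies between the oxygen-bearing C9 and the isopropenyl-bearing C7, so C8 and C9 are both acceptor-type carbons. A nitro group on a C7=C8 double bond turns C8 into a donor toward a C9 aldehyde, then makes C7 the acceptor for the isopropenyl group, and is finally converted into the C8 carbonyl.
4. Stereochemistry: C10 from the amine catalyst; C5 by allylation anti to the C10 substituent; C4 and C3 by equatorial (thermodynamic) control; C9 by chair closure that avoids the axial C5 methyl; C7 by α-face addition anti to that methyl.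

Key step: step 11

Remark: the target descriptors (3R,4R,5R,7S,9S,10R in eremophilane numbering) define a trans-fused decalin with the C5 methyl axial and every other ring substituent equatorial; the route is planned for this arrangement.

**Step 1**
Reactants: 1 3-[(tert-butyldimethylsilyl)oxy]propanal; 2 pent-1-en-3-one
Product: 3 (2S)-2-{[(tert-butyldimethylsilyl)oxy]methyl}-5-oxoheptanal
Conditions: (S)-2-[methoxy(diphenyl)methyl]pyrrolidine (5 mol%), ethyl 3,4-dihydroxybenzoate (20 mol%), neat, 4 °C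
Reagents that add atoms: none
Why: Enamine-catalysed asymmetric Michael addition of an aldehyde to a vinyl ketone forms C1–C10; the diarylmethyl ether group of the (S)-catalyst shields one face of the (E)-enamine, so attack of the enone on the open face should set C10 as drawn (2S).

**Step 2**
Reactants: 3 (2S)-2-{[(tert-butyldimethylsilyl)oxy]methyl}-5-oxoheptanal
Product: 4 (4R)-4-{[(tert-butyldimethylsilyl)oxy]methyl}-2-methylcyclohex-2-en-1-one
Conditions: Bn2NH·CF3CO2H (20 mol%), toluene, 50 °C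
Reagents that add atoms: none
Why: Intramolecular aldol condensation in which the ethyl-ketone α-carbon (C4) attacks the aldehyde carbon (C5) is the only six-membered mode; the near-neutral ammonium salt should spare the C10 stereocentre and the β-silyloxy group, and no new stereocentre is formed.

**Step 3**
Reactants: 4 (4R)-4-{[(tert-butyldimethylsilyl)oxy]methyl}-2-methylcyclohex-2-en-1-one
Product: 5 tert-butyl{[(1R,2S)-2,3-dimethyl-4-(trimethylsilyloxy)cyclohex-3-en-1-yl]methoxy}dimethylsilane
Conditions: Me2CuLi (from CuI and MeLi), Me3SiCl, Et2O/THF, −78 °C; Et3N, aq. NaHCO3 work-up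
Reagents that add atoms: lithium dimethylcuprate [Li+].C[Cu-]C; chlorotrimethylsilane C[Si](C)(C)Cl
Why: Silyl-accelerated cuprate conjugate addition with enolate trapping places C14 on C5 trans to the C10 substituent (this centre is erased in step 4) and gives the regiodefined silyl enol ether.

**Step 4**
Reactants: 5 tert-butyl{[(1R,2S)-2,3-dimethyl-4-(trimethylsilyloxy)cyclohex-3-en-1-yl]methoxy}dimethylsilane
Product: 6 (4R)-4-{[(tert-butyldimethylsilyl)oxy]methyl}-2,3-dimethylcyclohex-2-en-1-one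
Conditions: Pd(OAc)2 (1.0 equiv), MeCN, rt
Reagents that add atoms: none
Why: Saegusa–Ito oxidation; β-hydride elimination of the palladium enolate toward C5–H should give the tetrasubstituted enone, the same conjugate addition/dehydrogenation sequence that is routine for making 2,3-dimethylcyclohexenones from 2-methylcyclohexenones, and no stereocentre is created.

**Step 5**
Reactants: 6 (4R)-4-{[(tert-butyldimethylsilyl)oxy]methyl}-2,3-dimethylcyclohex-2-en-1-one
Product: 8 (2R,3S,4R)-4-{[(tert-butyldimethylsilyl)oxy]methyl}-2,3-dimethyl-3-(prop-2-en-1-yl)cyclohexan-1-one, via trichlorotitanium enolate 7 (not isolated)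
Conditions: CH2=CHCH2SiMe3, TiCl4, CH2Cl2, −78 °C; H2O; then K2CO3 (cat.), MeOH, rt
Reagents that add atoms: allyltrimethylsilane C=CC[Si](C)(C)C
Why: Hosomi–Sakurai conjugate allylation builds the quaternary C5 with the allyl group entering anti to the pseudoaxial C10 substituent (C6 trans to C9, C14 cis to C9), and protonation with base equilibration should leave the C4 methyl equatorial, cis to C14.

**Step 6**
Reactants: 8 (2R,3S,4R)-4-{[(tert-butyldimethylsilyl)oxy]methyl}-2,3-dimethyl-3-(prop-2-en-1-yl)cyclohexan-1-one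
Product: 9 (1R,2R,3S,4R)-4-{[(tert-butyldimethylsilyl)oxy]methyl}-2,3-dimethyl-3-(prop-2-en-1-yl)cyclohexan-1-ol
Conditions: Li, NH3(l), THF, MeOH, −78 °C; NH4Cl
Reagents that add atoms: none
Why: Dissolving-metal ketone reduction under thermodynamic control should give the equatorial C3 alcohol (trans to the C4 methyl), which small hydrides would not secure because the axial C5 methyl blocks axial attack; the terminal alkene and silyl ether are inert.

**Step 7**
Reactants: 9 (1R,2R,3S,4R)-4-{[(tert-butyldimethylsilyl)oxy]methyl}-2,3-dimethyl-3-(prop-2-en-1-yl)cyclohexan-1-ol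
Product: 10 (1R,2R,3S,4R)-4-{[(tert-butyldimethylsilyl)oxy]methyl}-2,3-dimethyl-3-(prop-2-en-1-yl)cyclohexyl 3-methylbut-2-enoate
Conditions: 3-methylbut-2-enoyl chloride, pyridine, DMAP (cat.), CH2Cl2, 0 °C to rt
Reagents that add atoms: 3-methylbut-2-enoyl chloride CC(C)=CC(Cl)=O
Why: Nucleophilic-catalysed O-acylation of the equatorial secondary alcohol proceeds with retention at C3; pyridine instead of a trialkylamine limits deconjugation through a vinylketene.

**Step 8**
Reactants: 10 (1R,2R,3S,4R)-4-{[(tert-butyldimethylsilyl)oxy]methyl}-2,3-dimethyl-3-(prop-2-en-1-yl)cyclohexyl 3-methylbut-2-enoate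
Product: 11 (1R,2R,3S,4R)-4-{[(tert-butyldimethylsilyl)oxy]methyl}-2,3-dimethyl-3-[(2E)-3-nitroprop-2-en-1-yl]cyclohexyl 3-methylbut-2-enoate
Conditions: AgNO2 (3 equiv), TEMPO (0.4 equiv), 4 Å molecular sieves, ClCH2CH2Cl, 70 °C
Reagents that add atoms: silver nitrite [Ag+].[O-]N=O
Why: Radical nitration of a terminal alkene: nitrogen dioxide adds to the terminal carbon (C8) and nitroxyl-assisted hydrogen abstraction gives the conjugated (E)-nitroalkene, while the electron-poor trisubstituted ester alkene should not react.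

**Step 9**
Reactants: 11 (1R,2R,3S,4R)-4-{[(tert-butyldimethylsilyl)oxy]methyl}-2,3-dimethyl-3-[(2E)-3-nitroprop-2-en-1-yl]cyclohexyl 3-methylbut-2-enoate
Product: 12 (1R,2R,3S,4R)-4-(hydroxymethyl)-2,3-dimethyl-3-[(2E)-3-nitroprop-2-en-1-yl]cyclohexyl 3-methylbut-2-enoate
Conditions: HF·pyridine, THF, 0 °C to rt
Reagents that add atoms: none
Why: Fluoride-mediated silyl ether cleavage under acidic buffering, chosen so that no alkoxide forms that could add to the nitroalkene.

**Step 10**
Reactants: 12 (1R,2R,3S,4R)-4-(hydroxymethyl)-2,3-dimethyl-3-[(2E)-3-nitroprop-2-en-1-yl]cyclohexyl 3-methylbut-2-enoate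
Product: 13 (1R,2R,3R,4R)-4-formyl-2,3-dimethyl-3-[(2E)-3-nitroprop-2-en-1-yl]cyclohexyl 3-methylbut-2-enoate
Conditions: Dess–Martin periodinane, NaHCO3, CH2Cl2, 0 °C to rt
Reagents that add atoms: none
Why: Buffered hypervalent-iodine oxidation of the primary alcohol gives the C9 aldehyde without epimerising the adjacent C10 centre.

**Step 11**
Reactants: 13 (1R,2R,3R,4R)-4-formyl-2,3-dimethyl-3-[(2E)-3-nitroprop-2-en-1-yl]cyclohexyl 3-methylbut-2-enoate
Product: 15 (1R,2R,4aR,5S,8aR)-5-hydroxy-1,8a-dimethyl-6-nitro-1,2,3,4,4a,5,8,8a-octahydronaphthalen-2-yl 3-methylbut-2-enoate, via imidazolyl nitro alcohol 14 (not isolated)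
Conditions: imidazole (1.0 equiv), THF, rt
Reagents that add atoms: none
Why: Proposed new method: an intramolecular Morita–Baylis–Hillman cyclisation of a nitroalkene onto a non-activated aldehyde, in which imidazole adds reversibly to C7, the resulting C8 nitronate (the future carbonyl carbon acting as a donor) attacks the C9 aldehyde in a Henry step, and E1cB loss of imidazole from 14 through the acidic C8–H restores the C7=C8 nitroalkene. The closest known reaction types are the imidazole- or DMAP-mediated intermolecular Morita–Baylis–Hillman reactions of conjugated nitroalkenes with formaldehyde or glyoxylates and thiolate-triggered Michael–Henry tandem reactions; here the tether should make up for the lower electrophilicity of an α-branched aldehyde. Ring B closes in a 6-(enolexo)-exo-trig mode, with the nitronate C=N and the aldehyde C=O both outside the new ring. The only new stereocentre kept in 15 is C9: in the chair transition state the alkoxide takes the equatorial (α) position because the axial position is 1,3-diaxial to the angular C5 methyl, and the reversibility of the Henry step lets this preference be expressed. The step needs C-attack by C8 rather than oligomerisation or enolisation at C10, which a weakly basic nucleophilic catalyst should secure, and it needs loss of imidazole rather than water, which follows because only the C7 substituent is a good leaving group β to the nitronate.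

**Step 12**
Reactants: 15 (1R,2R,4aR,5S,8aR)-5-hydroxy-1,8a-dimethyl-6-nitro-1,2,3,4,4a,5,8,8a-octahydronaphthalen-2-yl 3-methylbut-2-enoate
Product: 17 (1R,2R,4aR,5S,7S,8aR)-5-hydroxy-1,8a-dimethyl-6-oxo-7-(prop-1-en-2-yl)decahydronaphthalen-2-yl 3-methylbut-2-enoate, via magnesium nitronate 16 (not isolated)
Conditions: CH2=C(CH3)MgBr (2.5 equiv), CuBr·SMe2 (20 mol%), THF, −78 °C; then aq. TiCl3, NH4OAc, THF/H2O, 0 °C to rt
Reagents that add atoms: isopropenylmagnesium bromide CC(=C)[Mg]Br; water O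
Why: Copper-catalysed conjugate addition to the cyclic nitroalkene followed by a reductive Nef reaction in the same flask: the isopropenyl group should enter C7 from the α face, anti to the axial C5 methyl and on the side of the C9 magnesium alkoxide, ending equatorial (also the thermodynamic C7 epimer of the ketone), and trivalent titanium reduces the nitronate to an imine that hydrolyses to the C8 ketone.

**Step 13**
Reactants: 17 (1R,2R,4aR,5S,7S,8aR)-5-hydroxy-1,8a-dimethyl-6-oxo-7-(prop-1-en-2-yl)decahydronaphthalen-2-yl 3-methylbut-2-enoate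
Product: 18 (1R,2R,4aR,5S,7S,8aR)-1,8a-dimethyl-5-{[(2E)-2-methylbut-2-enoyl]oxy}-6-oxo-7-(prop-1-en-2-yl)decahydronaphthalen-2-yl 3-methylbut-2-enoate
Conditions: (E)-2-methylbut-2-enoyl chloride, pyridine, DMAP (cat.), CH2Cl2, 0 °C
Reagents that add atoms: (E)-2-methylbut-2-enoyl chloride C/C=C(\C)C(Cl)=O
Why: O-acylation of the equatorial α-ketol under mild conditions keeps the C9 and C7 configurations and the E geometry of the acyl group.

**Compound list**
1 | 3-[(tert-butyldimethylsilyl)oxy]propanal | O=CCCO[Si](C)(C)C(C)(C)C | starting material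
2 | pent-1-en-3-one | C=CC(=O)CC | starting material
3 | (2S)-2-{[(tert-butyldimethylsilyl)oxy]methyl}-5-oxoheptanal | CCC(=O)CC[C@H](C=O)CO[Si](C)(C)C(C)(C)C | intermediate
4 | (4R)-4-{[(tert-butyldimethylsilyl)oxy]methyl}-2-methylcyclohex-2-en-1-one | CC1=C[C@H](CO[Si](C)(C)C(C)(C)C)CCC1=O | intermediate
5 | tert-butyl{[(1R,2S)-2,3-dimethyl-4-(trimethylsilyloxy)cyclohex-3-en-1-yl]methoxy}dimethylsilane | C[C@@H]1C(C)=C(O[Si](C)(C)C)CC[C@H]1CO[Si](C)(C)C(C)(C)C | intermediate
6 | (4R)-4-{[(tert-butyldimethylsilyl)oxy]methyl}-2,3-dimethylcyclohex-2-en-1-one | CC1=C(C)C(=O)CC[C@H]1CO[Si](C)(C)C(C)(C)C | intermediate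
7 | trichloro{[(3S,4R)-4-{[(tert-butyldimethylsilyl)oxy]methyl}-2,3-dimethyl-3-(prop-2-en-1-yl)cyclohex-1-en-1-yl]oxy}titanium | C=CC[C@]1(C)C(C)=C(O[Ti](Cl)(Cl)Cl)CC[C@H]1CO[Si](C)(C)C(C)(C)C | intermediate
8 | (2R,3S,4R)-4-{[(tert-butyldimethylsilyl)oxy]methyl}-2,3-dimethyl-3-(prop-2-en-1-yl)cyclohexan-1-one | C=CC[C@]1(C)[C@@H](C)C(=O)CC[C@H]1CO[Si](C)(C)C(C)(C)C | intermediate
9 | (1R,2R,3S,4R)-4-{[(tert-butyldimethylsilyl)oxy]methyl}-2,3-dimethyl-3-(prop-2-en-1-yl)cyclohexan-1-ol | C=CC[C@]1(C)[C@@H](C)[C@H](O)CC[C@H]1CO[Si](C)(C)C(C)(C)C | intermediate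
10 | (1R,2R,3S,4R)-4-{[(tert-butyldimethylsilyl)oxy]methyl}-2,3-dimethyl-3-(prop-2-en-1-yl)cyclohexyl 3-methylbut-2-enoate | C=CC[C@]1(C)[C@@H](C)[C@H](OC(=O)C=C(C)C)CC[C@H]1CO[Si](C)(C)C(C)(C)C | intermediate
11 | (1R,2R,3S,4R)-4-{[(tert-butyldimethylsilyl)oxy]methyl}-2,3-dimethyl-3-[(2E)-3-nitroprop-2-en-1-yl]cyclohexyl 3-methylbut-2-enoate | [O-][N+](=O)/C=C/C[C@]1(C)[C@@H](C)[C@H](OC(=O)C=C(C)C)CC[C@H]1CO[Si](C)(C)C(C)(C)C | intermediate
12 | (1R,2R,3S,4R)-4-(hydroxymethyl)-2,3-dimethyl-3-[(2E)-3-nitroprop-2-en-1-yl]cyclohexyl 3-methylbut-2-enoate | [O-][N+](=O)/C=C/C[C@]1(C)[C@@H](C)[C@H](OC(=O)C=C(C)C)CC[C@H]1CO | intermediate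
13 | (1R,2R,3R,4R)-4-formyl-2,3-dimethyl-3-[(2E)-3-nitroprop-2-en-1-yl]cyclohexyl 3-methylbut-2-enoate | [O-][N+](=O)/C=C/C[C@]1(C)[C@@H](C)[C@H](OC(=O)C=C(C)C)CC[C@H]1C=O | intermediate
14 | (1R,2R,4aR,5S,6S,7R,8aR)-5-hydroxy-7-(1H-imidazol-1-yl)-1,8a-dimethyl-6-nitrodecahydronaphthalen-2-yl 3-methylbut-2-enoate | c1cn(cn1)[C@@H]1C[C@]2(C)[C@@H](C)[C@H](OC(=O)C=C(C)C)CC[C@H]2[C@H](O)[C@H]1[N+](=O)[O-] | intermediate
15 | (1R,2R,4aR,5S,8aR)-5-hydroxy-1,8a-dimethyl-6-nitro-1,2,3,4,4a,5,8,8a-octahydronaphthalen-2-yl 3-methylbut-2-enoate | [O-][N+](=O)C1=CC[C@]2(C)[C@@H](C)[C@H](OC(=O)C=C(C)C)CC[C@H]2[C@@H]1O | intermediate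
16 | bis(bromomagnesium) C6-nitronate C5-alkoxide of (1R,2R,4aR,5S,7S,8aR)-5-hydroxy-1,8a-dimethyl-6-nitro-7-(prop-1-en-2-yl)decahydronaphthalen-2-yl 3-methylbut-2-enoate | C=C(C)[C@@H]1C[C@]2(C)[C@@H](C)[C@H](OC(=O)C=C(C)C)CC[C@H]2[C@H]([O-])C1=[N+]([O-])[O-].[Mg+2].[Mg+2].[Br-].[Br-] | intermediate
17 | (1R,2R,4aR,5S,7S,8aR)-5-hydroxy-1,8a-dimethyl-6-oxo-7-(prop-1-en-2-yl)decahydronaphthalen-2-yl 3-methylbut-2-enoate | C=C(C)[C@@H]1C[C@]2(C)[C@@H](C)[C@H](OC(=O)C=C(C)C)CC[C@H]2[C@H](O)C1=O | intermediate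
18 | (1R,2R,4aR,5S,7S,8aR)-1,8a-dimethyl-5-{[(2E)-2-methylbut-2-enoyl]oxy}-6-oxo-7-(prop-1-en-2-yl)decahydronaphthalen-2-yl 3-methylbut-2-enoate | C=C(C)[C@@H]1C[C@]2(C)[C@@H](C)[C@H](OC(=O)C=C(C)C)CC[C@H]2[C@H](OC(=O)/C(C)=C/C)C1=O | target

**Step count and risks**
Total steps: 13. Longest linear sequence: 13 steps (1 and 2 to 18).

Steps most likely to fail:

1. Step 11 (proposed new method). The ring closure may not compete with reversal of the imidazole adduct or with oligomerisation of the nitroalkene, because the aldehyde is α-branched and not activated. Fallback from 13, returning at 15: treatment with PhSH and catalytic Et3N in THF should trigger a thiolate Michael addition at C7 followed by intramolecular Henry closure of the C8 nitronate onto C9, giving (1R,2R,4aR,5S,6R,7R,8aR)-5-hydroxy-1,8a-dimethyl-6-nitro-7-(phenylsulfanyl)decahydronaphthalen-2-yl 3-methylbut-2-enoate F1. Oxidation with one equivalent of mCPBA at −78 °C would give the sulfoxide, the 7-(benzenesulfinyl) analogue F2, and DBU-promoted elimination through the acidic C8–H would regenerate the C7=C8 nitroalkene 15.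

2. Step 5. Conjugate allylation at the tetrasubstituted, doubly flanked β-carbon may stall, or the Lewis acid may strip the silyl ether before addition. Fallback from 6, returning at 8: 1,2-addition of CH2=CHCH2MgBr to the ketone, expected mainly anti to the C10 substituent, gives (1R,4R)-4-{[(tert-butyldimethylsilyl)oxy]methyl}-2,3-dimethyl-1-(prop-2-en-1-yl)cyclohex-2-en-1-ol F3. KH with 18-crown-6 in THF would then effect an anionic oxy-Cope rearrangement that moves the allyl group suprafacially from C3 to C5, and protonation of the resulting enolate with equilibration gives 8.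

3. Step 12. The one-flask sequence may break down at the Nef stage, through incomplete reduction of the hydroxy nitronate or retro-Henry opening of ring B. Fallback from 15, returning at 17: the cuprate addition is quenched with NH4Cl to isolate (1R,2R,4aR,5S,6S,7S,8aR)-5-hydroxy-1,8a-dimethyl-6-nitro-7-(prop-1-en-2-yl)decahydronaphthalen-2-yl 3-methylbut-2-enoate F4. The secondary nitro group is reduced with SnCl2, PhSH and Et3N to the oxime, (1R,2R,4aR,5S,7S,8aR)-5-hydroxy-6-(hydroxyimino)-1,8a-dimethyl-7-(prop-1-en-2-yl)decahydronaphthalen-2-yl 3-methylbut-2-enoate F5, and mild hydrolytic deoximation (aq. NaHSO3, EtOH) gives 17.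

**Further compounds**
F1 | step 11 | (1R,2R,4aR,5S,6R,7R,8aR)-5-hydroxy-1,8a-dimethyl-6-nitro-7-(phenylsulfanyl)decahydronaphthalen-2-yl 3-methylbut-2-enoate | c1ccccc1S[C@@H]1C[C@]2(C)[C@@H](C)[C@H](OC(=O)C=C(C)C)CC[C@H]2[C@H](O)[C@H]1[N+](=O)[O-]
F2 | step 11 | (1R,2R,4aR,5S,6R,7R,8aR)-7-(benzenesulfinyl)-5-hydroxy-1,8a-dimethyl-6-nitrodecahydronaphthalen-2-yl 3-methylbut-2-enoate (sulfur configuration undefined) | [O-][S+](c1ccccc1)[C@@H]1C[C@]2(C)[C@@H](C)[C@H](OC(=O)C=C(C)C)CC[C@H]2[C@H](O)[C@H]1[N+](=O)[O-]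
F3 | step 5 | (1R,4R)-4-{[(tert-butyldimethylsilyl)oxy]methyl}-2,3-dimethyl-1-(prop-2-en-1-yl)cyclohex-2-en-1-ol | CC1=C(C)[C@](O)(CC=C)CC[C@H]1CO[Si](C)(C)C(C)(C)C
F4 | step 12 | (1R,2R,4aR,5S,6S,7S,8aR)-5-hydroxy-1,8a-dimethyl-6-nitro-7-(prop-1-en-2-yl)decahydronaphthalen-2-yl 3-methylbut-2-enoate | C=C(C)[C@@H]1C[C@]2(C)[C@@H](C)[C@H](OC(=O)C=C(C)C)CC[C@H]2[C@H](O)[C@H]1[N+](=O)[O-]
F5 | step 12 | (1R,2R,4aR,5S,7S,8aR)-5-hydroxy-6-(hydroxyimino)-1,8a-dimethyl-7-(prop-1-en-2-yl)decahydronaphthalen-2-yl 3-methylbut-2-enoate (oxime geometry undefined) | C=C(C)[C@@H]1C[C@]2(C)[C@@H](C)[C@H](OC(=O)C=C(C)C)CC[C@H]2[C@H](O)C1=NO
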